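Assumption: the SMILES is read as one S stereocentre (OH > butenolide carbon > CH2 > H) and two E trisubstituted alkenes; dihydro-β-ionone, furan-3-carbaldehyde, allenylboronic acid pinacol ester and (S)-TRIP are bought.

## Retrosynthetic overview

1. The butenolide is the only ring made, and it is made last: a protecting-group-free singlet-oxygen dearomatization of a 3-furyl triene diol, with borohydride reduction and lactonization in the same flask.
2. The furyl triene diol comes from a B-alkyl Suzuki coupling of a furyl dienediol (right half) with an E-vinyl iodide (left half; the cyclohexene ring is bought in as dihydro-β-ionone).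
3. The dienediol comes from (S)-1-(furan-3-yl)but-3-yn-1-ol by hydroxymethylation and alkoxide-directed anti-vinylmagnesiation, which fixes the E allylic alcohol.
4. The homopropargylic alcohol comes from furan-3-carbaldehyde by catalytic asymmetric propargylation, which sets the only stereocentre.
5. The vinyl iodide comes from dihydro-β-ionone by methyl ketone to alkyne conversion, then zirconium-catalysed methylalumination and iodination.

## Route

Step 1
Reactants: 1 dihydro-β-ionone [4-(2,6,6-trimethylcyclohex-1-en-1-yl)butan-2-one]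
Product: 3 2-(but-3-yn-1-yl)-1,3,3-trimethylcyclohex-1-ene, via enol phosphate 2 (not isolated)
Conditions: LiN(iPr)2 (1.1 equiv), THF, −78 °C; ClP(O)(OEt)2 (1.1 equiv), −78 °C to rt; then LiN(iPr)2 (2.3 equiv), −78 °C to rt; H2O
Reagents that add atoms: none
Why: Kinetic deprotonation at the methyl group, O-phosphorylation and base-induced elimination of the enol phosphate (Negishi methyl ketone to alkyne synthesis) give the terminal alkyne; no stereocentre is involved.

Step 2
Reactants: 3 2-(but-3-yn-1-yl)-1,3,3-trimethylcyclohex-1-ene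
Product: 5 2-[(3E)-4-iodo-3-methylbut-3-en-1-yl]-1,3,3-trimethylcyclohex-1-ene, via alkenylalane 4 (not isolated)
Conditions: Me3Al (2.5 equiv), Cp2ZrCl2 (0.25 equiv), CH2Cl2, 0 °C to rt, 12 h; then I2 (1.3 equiv), THF, −30 to 0 °C
Reagents that add atoms: trimethylaluminium, C[Al](C)C; iodine, II
Why: Negishi zirconium-catalysed syn-methylalumination puts methyl on the internal and aluminium on the terminal alkyne carbon, and iodinolysis with retention gives the E-iodide; the tetrasubstituted ring alkene is inert.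

Step 3
Reactants: 6 furan-3-carbaldehyde
Product: 8 (1S)-1-(furan-3-yl)but-3-yn-1-ol, via borate ester 7 (not isolated)
Conditions: allenylboronic acid pinacol ester (1.5 equiv), (S)-TRIP [(S)-3,3'-bis(2,4,6-triisopropylphenyl)-1,1'-binaphthyl-2,2'-diyl hydrogen phosphate] (5 mol%), 4 Å MS, toluene, −20 °C, 72 h; aqueous work-up
Reagents that add atoms: allenylboronic acid pinacol ester, C=C=CB1OC(C)(C)C(C)(C)O1
Why: Chiral phosphoric acid-catalysed propargylation (SE2′ transfer from the allenylboronate through a closed six-membered transition state) in which the (S)-catalyst directs attack to the Si face of the aldehyde and so sets the S carbinol; the sense is assigned by analogy with aryl aldehydes (R-catalyst gives R-alcohols) and is checked by Mosher ester analysis.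

Step 4
Reactants: 8 (1S)-1-(furan-3-yl)but-3-yn-1-ol
Product: 11 (2E,5S)-2-ethenyl-5-(furan-3-yl)pent-2-ene-1,5-diol, via bis(chloromagnesium) alkoxide 9 (not isolated), via oxamagnesacycle 10 (not isolated)
Conditions: EtMgCl (2.1 equiv), THF, 0 to 40 °C; (CH2O)n (1.3 equiv), 45 °C, 2 h; then CH2=CHMgCl (5 equiv), THF–toluene, 75 °C, 16 h; sat. aq. NH4Cl, 0 °C
Reagents that add atoms: paraformaldehyde (as formaldehyde), C=O; vinylmagnesium chloride, C=C[Mg]Cl
Why: Iotsich hydroxymethylation of the alkynylmagnesium gives the propargylic magnesium alkoxide, which directs anti-carbomagnesiation (Duboudin–Fallis type): vinyl adds to the carbon next to CH2O and magnesium is held on the other carbon in a five-membered chelate, so protonation gives the E-dienol with CH2OH trans to the carbinol arm, the stereocentre being untouched.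

Step 5
Reactants: 11 (2E,5S)-2-ethenyl-5-(furan-3-yl)pent-2-ene-1,5-diol; 5 2-[(3E)-4-iodo-3-methylbut-3-en-1-yl]-1,3,3-trimethylcyclohex-1-ene
Product: 13 (1S,3E,7E)-1-(furan-3-yl)-4-(hydroxymethyl)-8-methyl-10-(2,6,6-trimethylcyclohex-1-en-1-yl)deca-3,7-dien-1-ol, via tris-boryl adduct 12 (not isolated)
Conditions: 9-BBN (3.3 equiv), THF, 0 °C to rt, 4 h; then 5 (1.0 equiv), PdCl2(dppf) (5 mol%), AsPh3 (5 mol%), 3 M aq. NaOH, THF–DMF, rt to 50 °C
Reagents that add atoms: none
Why: Anti-Markovnikov hydroboration of the monosubstituted vinyl group by 9-BBN (the two OH groups are capped in the flask as borinates, hence the excess) and B-alkyl Suzuki–Miyaura coupling with retention of the iodide geometry join the halves, leaving both trisubstituted alkenes E.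

Step 6
Reactants: 13 (1S,3E,7E)-1-(furan-3-yl)-4-(hydroxymethyl)-8-methyl-10-(2,6,6-trimethylcyclohex-1-en-1-yl)deca-3,7-dien-1-ol
Product: 16 4-[(1S,3E,7E)-1-hydroxy-4-(hydroxymethyl)-8-methyl-10-(2,6,6-trimethylcyclohex-1-en-1-yl)deca-3,7-dien-1-yl]furan-2(5H)-one, via furan endoperoxide 14 (not isolated), via hydroxybutenolide 15 (not isolated)
Conditions: O2, tetraphenylporphyrin (1 mol%), iPr2NEt (5 equiv), CH2Cl2, visible light, −78 °C, 1–2 h; Ar purge; then NaBH4 (3 equiv), EtOH, −78 to 0 °C; then 1 M HCl to pH 2, rt, 1 h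
Reagents that add atoms: dioxygen, O=O
Why: Singlet-oxygen [4+2] cycloaddition dearomatizes the furan, the hindered amine removes the less hindered C5–H of the endoperoxide (Kornblum–DeLaMare fragmentation) to give the 4-substituted 5-hydroxybutenolide regioselectively, and borohydride reduction of its open aldehyde form followed by acid lactonization gives the 4-substituted furan-2(5H)-one without touching the carbinol stereocentre.

## Compound list

1 | dihydro-β-ionone, 4-(2,6,6-trimethylcyclohex-1-en-1-yl)butan-2-one | CC(=O)CCC1=C(C)CCCC1(C)C | starting material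
2 | diethyl 4-(2,6,6-trimethylcyclohex-1-en-1-yl)but-1-en-2-yl phosphate (enol phosphate, not isolated) | C=C(CCC1=C(C)CCCC1(C)C)OP(=O)(OCC)OCC | intermediate
3 | 2-(but-3-yn-1-yl)-1,3,3-trimethylcyclohex-1-ene | C#CCCC1=C(C)CCCC1(C)C | intermediate
4 | dimethyl[(1E)-2-methyl-4-(2,6,6-trimethylcyclohex-1-en-1-yl)but-1-en-1-yl]alumane (alkenylalane, not isolated) | C[Al](C)/C=C(\C)CCC1=C(C)CCCC1(C)C | intermediate
5 | 2-[(3E)-4-iodo-3-methylbut-3-en-1-yl]-1,3,3-trimethylcyclohex-1-ene | I/C=C(\C)CCC1=C(C)CCCC1(C)C | intermediate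
6 | furan-3-carbaldehyde | O=Cc1ccoc1 | starting material
7 | 2-{[(1S)-1-(furan-3-yl)but-3-yn-1-yl]oxy}-4,4,5,5-tetramethyl-1,3,2-dioxaborolane (borate ester, not isolated) | C#CC[C@H](OB1OC(C)(C)C(C)(C)O1)c1ccoc1 | intermediate
8 | (1S)-1-(furan-3-yl)but-3-yn-1-ol | C#CC[C@H](O)c1ccoc1 | intermediate
9 | bis(chloromagnesium) alkoxide of (1S)-1-(furan-3-yl)pent-3-yne-1,5-diol (not isolated) | Cl[Mg]OCC#CC[C@H](O[Mg]Cl)c1ccoc1 | intermediate
10 | oxamagnesacycle: 2,5-dihydro-1,2-oxamagnesole with vinyl on C4 and the (2S)-2-(chloromagnesiooxy)-2-(furan-3-yl)ethyl group on C3 (not isolated) | C=CC1=C(C[C@H](O[Mg]Cl)c2ccoc2)[Mg]OC1 | intermediate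
11 | (2E,5S)-2-ethenyl-5-(furan-3-yl)pent-2-ene-1,5-diol | C=C/C(=C\C[C@H](O)c1ccoc1)CO | intermediate
12 | tris-boryl adduct: 11 hydroborated at the terminal vinyl carbon by 9-BBN, both hydroxyls as 9-BBN borinates (not isolated) | C1CCC2CCCC1B2CC/C(=C\C[C@H](OB1C2CCCC1CCC2)c1ccoc1)COB1C2CCCC1CCC2 | intermediate
13 | (1S,3E,7E)-1-(furan-3-yl)-4-(hydroxymethyl)-8-methyl-10-(2,6,6-trimethylcyclohex-1-en-1-yl)deca-3,7-dien-1-ol | CC1=C(CC/C(C)=C/CC/C(=C\C[C@H](O)c2ccoc2)CO)C(C)(C)CCC1 | intermediate
14 | furan endoperoxide: (1S,3E,7E)-4-(hydroxymethyl)-8-methyl-1-(2,3,7-trioxabicyclo[2.2.1]hept-5-en-5-yl)-10-(2,6,6-trimethylcyclohex-1-en-1-yl)deca-3,7-dien-1-ol, both bridgehead diastereomers (not isolated) | CC1=C(CC/C(C)=C/CC/C(=C\C[C@H](O)C2=CC3OOC2O3)CO)C(C)(C)CCC1 | intermediate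
15 | hydroxybutenolide: 5-hydroxy-4-[(1S,3E,7E)-1-hydroxy-4-(hydroxymethyl)-8-methyl-10-(2,6,6-trimethylcyclohex-1-en-1-yl)deca-3,7-dien-1-yl]furan-2(5H)-one, lactol epimers, present as the open carboxylate in the flask (not isolated) | CC1=C(CC/C(C)=C/CC/C(=C\C[C@H](O)C2=CC(=O)OC2O)CO)C(C)(C)CCC1 | intermediate
16 | 4-[(1S,3E,7E)-1-hydroxy-4-(hydroxymethyl)-8-methyl-10-(2,6,6-trimethylcyclohex-1-en-1-yl)deca-3,7-dien-1-yl]furan-2(5H)-one | CC1=C(CC/C(C)=C/CC/C(=C\C[C@H](O)C2=CC(=O)OC2)CO)C(C)(C)CCC1 | target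

## Step count and risks

Total steps: 6 (steps 1–2 and steps 3–4 are parallel branches). Longest linear sequence: 4 (steps 3, 4, 5, 6 from furan-3-carbaldehyde; equally steps 1, 2, 5, 6 from dihydro-β-ionone).

Steps most likely to fail:

Step 4. The second (homopropargylic) alkoxide, residual formaldehyde or allene formation may make the telescoped anti-vinylmagnesiation slow or unselective. The fallback replaces carbomagnesiation by directed trans-hydrometalation and cross-coupling. It sets out from 8: n-BuLi (2.1 equiv) and paraformaldehyde give the isolated (1S)-1-(furan-3-yl)pent-3-yne-1,5-diol F1. Hydroxyl-directed trans-hydrostannation (Bu3SnH, [Cp*RuCl]4 cat., CH2Cl2, rt) places tin on the alkyne carbon next to CH2OH with hydrogen trans to it, giving (2Z,5S)-5-(furan-3-yl)-2-(tributylstannyl)pent-2-ene-1,5-diol F2. Stille coupling with vinyl bromide (Pd(PPh3)4, CuI, CsF, DMF) with retention comes back to the route at 11.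

Step 5. 9-BBN is consumed by the free hydroxyls, and the 2-substituted diene may be hydroborated unselectively or the alkylborane may couple poorly. The fallback moves the union two carbons along and uses carbomagnesiation in place of the Suzuki coupling. It sets out from 3 and from 9 (made in the flask from 8 as in step 4, with no vinyl Grignard added). Alkyne 3 is methylaluminated to 4 as in step 2; n-BuLi and then oxirane give (3E)-4-methyl-6-(2,6,6-trimethylcyclohex-1-en-1-yl)hex-3-en-1-ol F3. CBr4/PPh3 gives 2-[(3E)-6-bromo-3-methylhex-3-en-1-yl]-1,3,3-trimethylcyclohex-1-ene F4, and Mg in THF gives [(3E)-4-methyl-6-(2,6,6-trimethylcyclohex-1-en-1-yl)hex-3-en-1-yl]magnesium bromide F5. CuI-catalysed anti-carbomagnesiation of 9 with F5 (2.5 equiv, THF, reflux), then NH4Cl, comes back to the route at 13.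

Step 6 (the riskiest). Singlet oxygen can undergo ene reaction at the tetrasubstituted ring alkene, whose rate is not far below that of the furan, and the fragmentation regiochemistry or the reduction may not be clean on the unprotected triene diol. The fallback avoids singlet oxygen and sets out from 13. Sterically controlled C–H borylation ([Ir(OMe)(cod)]2, 4,4'-di-tert-butyl-2,2'-bipyridine, excess B2pin2, THF, rt to 50 °C) at the unhindered furan C5–H gives (1S,3E,7E)-4-(hydroxymethyl)-8-methyl-1-[5-(4,4,5,5-tetramethyl-1,3,2-dioxaborolan-2-yl)furan-3-yl]-10-(2,6,6-trimethylcyclohex-1-en-1-yl)deca-3,7-dien-1-ol F6. Oxidation (NaBO3·4H2O, THF/H2O, then Et3N) turns C–B into C–OH, and the 2-hydroxyfuran tautomerizes to the conjugated 4-substituted furan-2(5H)-one, coming back to the route at 16.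

## Further compounds

F1 | step 4 | (1S)-1-(furan-3-yl)pent-3-yne-1,5-diol | OCC#CC[C@H](O)c1ccoc1
F2 | step 4 | (2Z,5S)-5-(furan-3-yl)-2-(tributylstannyl)pent-2-ene-1,5-diol | CCCC[Sn](CCCC)(CCCC)/C(=C\C[C@H](O)c1ccoc1)CO
F3 | step 5 | (3E)-4-methyl-6-(2,6,6-trimethylcyclohex-1-en-1-yl)hex-3-en-1-ol | OCC/C=C(\C)CCC1=C(C)CCCC1(C)C
F4 | step 5 | 2-[(3E)-6-bromo-3-methylhex-3-en-1-yl]-1,3,3-trimethylcyclohex-1-ene | BrCC/C=C(\C)CCC1=C(C)CCCC1(C)C
F5 | step 5 | [(3E)-4-methyl-6-(2,6,6-trimethylcyclohex-1-en-1-yl)hex-3-en-1-yl]magnesium bromide | Br[Mg]CC/C=C(\C)CCC1=C(C)CCCC1(C)C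
F6 | step 6 | (1S,3E,7E)-4-(hydroxymethyl)-8-methyl-1-[5-(4,4,5,5-tetramethyl-1,3,2-dioxaborolan-2-yl)furan-3-yl]-10-(2,6,6-trimethylcyclohex-1-en-1-yl)deca-3,7-dien-1-ol | CC1=C(CC/C(C)=C/CC/C(=C\C[C@H](O)c2cc(B3OC(C)(C)C(C)(C)O3)oc2)CO)C(C)(C)CCC1
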